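The numbers in the tables come from a simulation for substances that don't exist; noise was put on by code.

Late in a fed run, single product competes with substrate for the same free partner. Early readings barely show this: the zeta run has 0.1% bis adduct at 25.0 h, against a scatter of 0.3 percentage points.

| flask | substrate | partner | remark | time |
|---|---|---|---|---|
| zeta | 16 mM | 1.7 equiv (fed, over 50 h) | run made earlier |  |
| beta | 16 mM | 6.2 equiv (fed, over 50 h) | run made earlier |  |
| Friday's | 16 mM | 1.50 equiv (fed, over 50 h) |  | 2.0 d |
| Sunday's | 16 mM | 2.00 equiv (fed, over 50 h) |  | 2.0 d |
| Saturday's | 16 mM | 4.00 equiv (fed, over 50 h) |  | 2.0 d |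

| run | time / h | bis adduct / % | single product / % |
|---|---|---|---|
| zeta | 2.00 | 0 | 0.1 |
| zeta | 4.00 | 0.1 | 0.6 |
| zeta | 6.00 | 0 | 1.5 |
| zeta | 12.0 | 0.3 | 6.2 |
| zeta | 25.0 | 0.1 | 22.2 |
| beta | 2.00 | 0 | 0.7 |
| beta | 6.00 | 0.1 | 6.4 |
| beta | 12.0 | 0.2 | 21.2 |
| beta | 15.0 | 0.7 | 30.3 |
| beta | 25.0 | 4.2 | 57.8 |

(each reading ± 0.3 percentage points)

- the numbers in the tables scatter with a standard deviation of 0.3 percentage points
- percentages count the whole charge, also what has not yet gone in
- a reading or a percentage of single product counts all its forms, free or not

* bis adduct at the end, in percent of the substrate charged, for each flask in turn (Friday's, Sunday's, Saturday's)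

Suppose both steps are first order in free [partner]. Then [partner] cancels from the ratio of their rates, and the feed profile cancels with it. Let a be [substrate] as a fraction of its charge and use ln(1/a) as the clock. While little single product has reacted further, bis adduct = s(ln(1/a) − 1 + a). In the beta run at 25.0 h, a is 38.0%, so the reading is s = 0.121: the selectivity factor, the rate constant of the second step over that of the first. The first step then uses partner [substrate]/(s[single product]) times as fast as the second, which is 5.44 at that moment in the beta run. This ratio falls as substrate turns into single product, so my own expectation is that the share of bis adduct among the products grows with the partner charge.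

The forecast puts the second step at 0.0038 per h per equiv against 0.030 for the first, “though this rests on few points”, and gives 2.6%, 4.4% and 14%.

The flasks give 2.44%, 4.09% and 12.6%, so the forecast is right within the tolerance.

    substrate + partner → single product (k = 1.90 M⁻¹ h⁻¹)
    partner + single product → bis adduct (k = 0.230 M⁻¹ h⁻¹)
    partner + bis adduct → tris adduct (k = 0.190 M⁻¹ h⁻¹)
    substrate → decomposition product (k = 1.60 × 10⁻⁵ h⁻¹)
    crystals ⇌ single product, rate k5*(cs5 - [single product]) while solid is left; crystals form when [single product] > cs5 (solubility = 13.0 mM, k = 6.20 h⁻¹)

In Friday's flask the first step uses partner 24 times as fast as the second at 1.21 d and 8.0 times as fast at 2.00 d, when 60% of the charged partner is still there unbound. With s = 0.121, the 48.0% substrate and 49.4% single product then in Friday's flask give a ratio of 8.03. In Saturday's flask at the end, 12.0% substrate and 74.3% single product give 1.33, with bis adduct at 12.6%.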